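**Retrosynthetic overview**

1. The side-chain ester C–O bond is formed second to last, from 5,8-di-O-MOM-shikonin and a silyl-protected 3-hydroxy-3-methylbutanoic acid; the two phenolic MOM ethers and the tertiary silyl ether come off in the final step.
2. The quinone ring is traced back to 1-naphthols (para-oxidation), and these to a 1,4-epoxy-1,4-dihydronaphthalene (bridge-opening isomerisation); both operations are run in one step without isolating the naphthols.
3. Key disconnection: C1–C8a and C4–C4a, a Diels–Alder addition of 3,6-bis(methoxymethoxy)benzyne to a 3-substituted furan. Quinone carbons C1–C4, with the side chain on C2, are the four carbons of a 3-substituted furan, and the benzo ring (C4a–C8a) carries identical oxygens on C5 and C8 and is therefore symmetric, so either orientation of the furan ends in the same 2-substituted quinone.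
4. The furan comes from furan-3-carbaldehyde by asymmetric allylboration (sets the only stereocentre), silylation and cross-metathesis with 2-methylbut-2-ene; the aryne precursor comes from bromohydroquinone.
5. Ring order: the benzo ring and the furan are bought; the second six-membered ring is closed in the key step as its 1,4-epoxide, then aromatised to the naphthol and oxidised to the quinone.

Key step: step 5

Remark: the allylborane is specified by its parent terpene, (−)-α-pinene, because this series delivers allyl to the Re face of aryl aldehydes and so gives the (R)-carbinol.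

**Route**

Step 1
Reactants: 1 bromohydroquinone
Product: 2 2-bromo-1,4-bis(methoxymethoxy)benzene
Conditions: MOMCl, i-Pr2NEt, CH2Cl2, 0 °C to rt, Ar
Reagents that add atoms: chloromethyl methyl ether, COCCl
Why: Standard O-alkylation of both phenols to MOM ethers under amine base, with the aryl bromide inert.

Step 2
Reactants: 3 furan-3-carbaldehyde
Product: 5 (1R)-1-(furan-3-yl)but-3-en-1-ol, via borinate ester 4 (not isolated)
Conditions: (+)-Ipc2BOMe [from (−)-α-pinene], allylMgBr, Et2O, 0 °C to rt; then 3, −78 °C; then NaOH, H2O2, 0 °C to rt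
Reagents that add atoms: allylmagnesium bromide, C=CC[Mg]Br
Why: Brown asymmetric allylboration, in which the (−)-α-pinene-derived B-allyldiisopinocampheylborane transfers allyl through a closed chair transition state to the Re face of the aldehyde and thereby sets the (R)-carbinol centre (3-furyl ranks above allyl, as phenyl does in the benzaldehyde case).

Step 3
Reactants: 5 (1R)-1-(furan-3-yl)but-3-en-1-ol
Product: 6 3-[(1R)-1-(tert-butyldimethylsilyloxy)but-3-en-1-yl]furan
Conditions: TBSCl, imidazole, DMF, rt
Reagents that add atoms: tert-butyldimethylsilyl chloride, CC(C)(C)[Si](C)(C)Cl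
Why: Routine silylation of a secondary alcohol at oxygen, which leaves the stereocentre untouched and makes the material less volatile.

Step 4
Reactants: 6 3-[(1R)-1-(tert-butyldimethylsilyloxy)but-3-en-1-yl]furan; 7 2-methylbut-2-ene
Product: 8 3-[(1R)-1-(tert-butyldimethylsilyloxy)-4-methylpent-3-en-1-yl]furan
Conditions: second-generation Grubbs catalyst (H2IMes)(PCy3)Cl2Ru=CHPh (cat.), 2-methylbut-2-ene/CH2Cl2, 40 °C, sealed vessel
Reagents that add atoms: none
Why: Olefin cross-metathesis of the terminal alkene with a large excess of 2-methylbut-2-ene should install the trisubstituted prenyl-type alkene with loss of propene, and furans and silyl ethers are tolerated.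

Step 5
Reactants: 2 2-bromo-1,4-bis(methoxymethoxy)benzene (excess); 8 3-[(1R)-1-(tert-butyldimethylsilyloxy)-4-methylpent-3-en-1-yl]furan
Product: 11 2-[(1R)-1-(tert-butyldimethylsilyloxy)-4-methylpent-3-en-1-yl]-5,8-bis(methoxymethoxy)-1,4-dihydro-1,4-epoxynaphthalene (both bridge diastereomers), via ortho-bromoaryllithium 9 (not isolated), via 3,6-bis(methoxymethoxy)benzyne 10 (not isolated)
Conditions: LiTMP (lithium 2,2,6,6-tetramethylpiperidide, from TMPH and n-BuLi, slow addition), THF, −78 °C to rt
Reagents that add atoms: none
Why: LiTMP, which cannot undergo bromine–lithium exchange, removes the ring proton of 2 lying between Br and an OMOM group (the most acidic site), and aryllithium 9 loses LiBr to give the symmetric aryne 10. The furan ring of 8 then adds across the strained triple bond as the 4π partner in a concerted suprafacial (4+2) cycloaddition; the closest known reaction type is the Diels–Alder trapping by furans of 3,6-dialkoxybenzynes made from 2-bromo-1,4-dialkoxybenzenes and amide bases. The six-membered carbocycle that becomes the quinone ring is closed intermolecularly as an annulation in which C1–C8a and C4–C4a form in the same step, leaving the furan oxygen as a 1,4-bridge. The two bridgehead carbons become stereocentres without control from the remote (R)-carbinol centre, so both bridge diastereomers are expected; this is harmless because those centres are erased in step 6. No regioselectivity is needed since 10 is symmetric, and the chemoselectivity needed (furan diene over the trisubstituted alkene, and over 9 or the amide as competing nucleophiles) rests on the high diene reactivity of furan, the bulk of LiTMP and TMPH, and slow addition of base to keep 9 dilute. The (R)-centre is not part of the reacting system and its proton should not be removed by the hindered amide at low temperature, so its configuration should be preserved.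

Step 6
Reactants: 11 2-[(1R)-1-(tert-butyldimethylsilyloxy)-4-methylpent-3-en-1-yl]-5,8-bis(methoxymethoxy)-1,4-dihydro-1,4-epoxynaphthalene
Product: 14 2-[(1R)-1-(tert-butyldimethylsilyloxy)-4-methylpent-3-en-1-yl]-5,8-bis(methoxymethoxy)naphthalene-1,4-dione, via 2-alkyl-1-naphthol 12 (not isolated), via 3-alkyl-1-naphthol 13 (not isolated)
Conditions: Cu(OTf)2 (cat.), 4 Å molecular sieves, CH2Cl2, 0 °C, Ar, short reaction time; then solvent exchanged for acetone, (KSO3)2NO (excess), KH2PO4 (aq), 0 °C to rt
Reagents that add atoms: Fremy's salt, dipotassium nitrosodisulfonate, [K+].[K+].[O]N(S(=O)(=O)[O-])S(=O)(=O)[O-]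
Why: Lewis acid-catalysed isomerisation of the 1,4-epoxy-1,4-dihydronaphthalene (C–O ionisation to a benzylic and allylic cation, 1,2-hydride shift, tautomerisation) removes the bridgehead stereocentres and should give mainly naphthol 12, since opening at C4 places charge on the substituted carbon C2, beside regioisomer 13, and Teuber oxidation of the crude, air-sensitive naphthols with two equivalents of the nitroxyl radical then converts each at its free para position into the same para-quinone because C5 and C8 carry identical groups.

Step 7
Reactants: 14 2-[(1R)-1-(tert-butyldimethylsilyloxy)-4-methylpent-3-en-1-yl]-5,8-bis(methoxymethoxy)naphthalene-1,4-dione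
Product: 15 2-[(1R)-1-hydroxy-4-methylpent-3-en-1-yl]-5,8-bis(methoxymethoxy)naphthalene-1,4-dione
Conditions: HF·pyridine, pyridine, THF, 0 °C to rt
Reagents that add atoms: none
Why: Fluoride-mediated desilylation under buffered, non-basic conditions that the quinone, the aryl MOM ethers and the alkene should tolerate, with the C–O bond of the stereocentre untouched.

Step 8
Reactants: 16 3-hydroxy-3-methylbutanoic acid
Product: 18 3-methyl-3-(triethylsilyloxy)butanoic acid, via bis-silylated ester 17 (not isolated)
Conditions: TESCl, imidazole, DMAP (cat.), DMF, rt; then K2CO3, MeOH/H2O/THF, 0 °C; citric acid work-up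
Reagents that add atoms: chlorotriethylsilane, CC[Si](Cl)(CC)CC
Why: Exhaustive silylation followed by selective solvolysis of the much more labile silyl ester leaves the tertiary alcohol masked, so the acid cannot lactonise, eliminate or oligomerise on activation.

Step 9
Reactants: 15 2-[(1R)-1-hydroxy-4-methylpent-3-en-1-yl]-5,8-bis(methoxymethoxy)naphthalene-1,4-dione; 18 3-methyl-3-(triethylsilyloxy)butanoic acid
Product: 19 (1R)-1-[5,8-bis(methoxymethoxy)-1,4-dioxo-1,4-dihydronaphthalen-2-yl]-4-methylpent-3-en-1-yl 3-methyl-3-(triethylsilyloxy)butanoate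
Conditions: DCC, DMAP (cat.), CH2Cl2, 0 °C to rt
Reagents that add atoms: none
Why: Steglich esterification acylates the only free hydroxyl at oxygen, so the configuration of the carbinol carbon is retained.

Step 10
Reactants: 19 (1R)-1-[5,8-bis(methoxymethoxy)-1,4-dioxo-1,4-dihydronaphthalen-2-yl]-4-methylpent-3-en-1-yl 3-methyl-3-(triethylsilyloxy)butanoate
Product: 20 beta-HIVS, (1R)-1-(5,8-dihydroxy-1,4-dioxo-1,4-dihydronaphthalen-2-yl)-4-methylpent-3-en-1-yl 3-hydroxy-3-methylbutanoate
Conditions: HCl (aq, 3 M)/THF/i-PrOH, 0 °C to rt, dark, Ar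
Reagents that add atoms: none
Why: Mild acid-catalysed acetal hydrolysis should remove both aryl MOM ethers (aided by the peri carbonyl groups) and the tertiary triethylsilyl ether, while the acyloxy-bearing stereocentre next to the electron-poor quinone should not ionise.

**Compound list**

1 | bromohydroquinone (2-bromobenzene-1,4-diol) | Oc1ccc(O)c(Br)c1 | starting material
2 | 2-bromo-1,4-bis(methoxymethoxy)benzene | COCOc1ccc(OCOC)c(Br)c1 | intermediate
3 | furan-3-carbaldehyde | O=Cc1ccoc1 | starting material
4 | (1R)-1-(furan-3-yl)but-3-en-1-yl diisopinocampheylborinate (Ipc groups from (−)-α-pinene) | C=CC[C@@H](OB([C@H]1C[C@H]2C[C@@H]([C@@H]1C)C2(C)C)[C@H]1C[C@H]2C[C@@H]([C@@H]1C)C2(C)C)c1ccoc1 | intermediate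
5 | (1R)-1-(furan-3-yl)but-3-en-1-ol | C=CC[C@@H](O)c1ccoc1 | intermediate
6 | 3-[(1R)-1-(tert-butyldimethylsilyloxy)but-3-en-1-yl]furan | C=CC[C@@H](O[Si](C)(C)C(C)(C)C)c1ccoc1 | intermediate
7 | 2-methylbut-2-ene | CC=C(C)C | starting material
8 | 3-[(1R)-1-(tert-butyldimethylsilyloxy)-4-methylpent-3-en-1-yl]furan | CC(C)=CC[C@@H](O[Si](C)(C)C(C)(C)C)c1ccoc1 | intermediate
9 | [2-bromo-3,6-bis(methoxymethoxy)phenyl]lithium | [Li]c1c(OCOC)ccc(OCOC)c1Br | intermediate
10 | 3,6-bis(methoxymethoxy)benzyne | COCOC1=CC=C(OCOC)C#C1 | intermediate
11 | 2-[(1R)-1-(tert-butyldimethylsilyloxy)-4-methylpent-3-en-1-yl]-5,8-bis(methoxymethoxy)-1,4-dihydro-1,4-epoxynaphthalene (both bridge diastereomers) | CC(C)=CC[C@@H](O[Si](C)(C)C(C)(C)C)C1=CC2OC1c1c(OCOC)ccc(OCOC)c12 | intermediate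
12 | 2-[(1R)-1-(tert-butyldimethylsilyloxy)-4-methylpent-3-en-1-yl]-5,8-bis(methoxymethoxy)naphthalen-1-ol | CC(C)=CC[C@@H](O[Si](C)(C)C(C)(C)C)c1ccc2c(OCOC)ccc(OCOC)c2c1O | intermediate
13 | 3-[(1R)-1-(tert-butyldimethylsilyloxy)-4-methylpent-3-en-1-yl]-5,8-bis(methoxymethoxy)naphthalen-1-ol | CC(C)=CC[C@@H](O[Si](C)(C)C(C)(C)C)c1cc(O)c2c(OCOC)ccc(OCOC)c2c1 | intermediate
14 | 2-[(1R)-1-(tert-butyldimethylsilyloxy)-4-methylpent-3-en-1-yl]-5,8-bis(methoxymethoxy)naphthalene-1,4-dione | CC(C)=CC[C@@H](O[Si](C)(C)C(C)(C)C)C1=CC(=O)c2c(OCOC)ccc(OCOC)c2C1=O | intermediate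
15 | 2-[(1R)-1-hydroxy-4-methylpent-3-en-1-yl]-5,8-bis(methoxymethoxy)naphthalene-1,4-dione | CC(C)=CC[C@@H](O)C1=CC(=O)c2c(OCOC)ccc(OCOC)c2C1=O | intermediate
16 | 3-hydroxy-3-methylbutanoic acid | CC(C)(O)CC(=O)O | starting material
17 | triethylsilyl 3-methyl-3-(triethylsilyloxy)butanoate | CC[Si](CC)(CC)OC(=O)CC(C)(C)O[Si](CC)(CC)CC | intermediate
18 | 3-methyl-3-(triethylsilyloxy)butanoic acid | CC[Si](CC)(CC)OC(C)(C)CC(=O)O | intermediate
19 | (1R)-1-[5,8-bis(methoxymethoxy)-1,4-dioxo-1,4-dihydronaphthalen-2-yl]-4-methylpent-3-en-1-yl 3-methyl-3-(triethylsilyloxy)butanoate | CC(C)=CC[C@@H](OC(=O)CC(C)(C)O[Si](CC)(CC)CC)C1=CC(=O)c2c(OCOC)ccc(OCOC)c2C1=O | intermediate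
20 | beta-HIVS, (1R)-1-(5,8-dihydroxy-1,4-dioxo-1,4-dihydronaphthalen-2-yl)-4-methylpent-3-en-1-yl 3-hydroxy-3-methylbutanoate | CC(C)=CC[C@@H](OC(=O)CC(C)(C)O)C1=CC(=O)c2c(O)ccc(O)c2C1=O | target

**Step count**

Total: 10 steps. Longest linear sequence: 8 steps (3 to 20 through steps 2, 3, 4, 5, 6, 7, 9 and 10).

**Steps most likely to fail**

Step 5 (key step). The aryne may be consumed by aryllithium 9 or by the amide instead of the dilute furan, and LiTMP may deprotonate the furan of 8 at its free α-position, so that little cycloadduct forms. The fallback sets out from 8 and avoids any amide base by pre-forming the aryllithium from a chloride. Commercial chlorohydroquinone (Oc1ccc(O)c(Cl)c1) would be converted with MOMCl and i-Pr2NEt into 2-chloro-1,4-bis(methoxymethoxy)benzene F1. F1 would be lithiated between Cl and OMOM with s-BuLi in THF at −78 °C, where chlorine does not exchange and the ortho-chloroaryllithium persists, to give [2-chloro-3,6-bis(methoxymethoxy)phenyl]lithium F2. Furan 8 would then be added and the mixture warmed to rt, so that loss of LiCl releases the same aryne 10 in the presence of the furan only. The fallback comes back to the route at 11.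

Step 6. In the first stage the Lewis acid may also ionise the MOM acetals, with loss of a MOM group or closure of the new peri hydroxyl onto the neighbouring acetal carbon, or may strip the allylic silyl ether, so that little naphthol reaches the oxidation. The fallback sets out from 11 and replaces cationic opening by a neutral transition-metal-catalysed isomerisation of the oxabicyclic alkene, in which the metal inserts into the bridge C–O bond and no free carbocation is formed, using [RuCl2(CO)3]2 (cat.) in ClCH2CH2Cl at 60 °C. No new compound is made (F0): the crude naphthols 12 and 13 would be oxidised with (KSO3)2NO as in step 6, and the fallback comes back to the route at 14.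

Step 10. The acid needed to hydrolyse the MOM ethers may also hydrate or cyclise the trisubstituted alkene, cleave the side-chain ester or dehydrate the tertiary β-hydroxy ester. The fallback sets out from 14 and unmasks the phenols before the ester exists, relying on the low reactivity of the chelated peri hydroxyls of shikonin toward acylation. Me2BBr in CH2Cl2 at −78 °C would cleave both MOM ethers and leave the silyl ether, giving 2-[(1R)-1-(tert-butyldimethylsilyloxy)-4-methylpent-3-en-1-yl]-5,8-dihydroxynaphthalene-1,4-dione F3. HF·pyridine/pyridine in THF would then give shikonin F4. DCC/DMAP esterification of F4 with acid 18 should acylate only the side-chain hydroxyl, giving (1R)-1-(5,8-dihydroxy-1,4-dioxo-1,4-dihydronaphthalen-2-yl)-4-methylpent-3-en-1-yl 3-methyl-3-(triethylsilyloxy)butanoate F5. Buffered HF·pyridine would finally remove the triethylsilyl group, and the fallback comes back to the route at 20.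

**Further compounds**

F1 | step 5 | 2-chloro-1,4-bis(methoxymethoxy)benzene | COCOc1ccc(OCOC)c(Cl)c1
F2 | step 5 | [2-chloro-3,6-bis(methoxymethoxy)phenyl]lithium | [Li]c1c(OCOC)ccc(OCOC)c1Cl
F0 | step 6 | none | none
F3 | step 10 | 2-[(1R)-1-(tert-butyldimethylsilyloxy)-4-methylpent-3-en-1-yl]-5,8-dihydroxynaphthalene-1,4-dione | CC(C)=CC[C@@H](O[Si](C)(C)C(C)(C)C)C1=CC(=O)c2c(O)ccc(O)c2C1=O
F4 | step 10 | shikonin, 5,8-dihydroxy-2-[(1R)-1-hydroxy-4-methylpent-3-en-1-yl]naphthalene-1,4-dione | CC(C)=CC[C@@H](O)C1=CC(=O)c2c(O)ccc(O)c2C1=O
F5 | step 10 | (1R)-1-(5,8-dihydroxy-1,4-dioxo-1,4-dihydronaphthalen-2-yl)-4-methylpent-3-en-1-yl 3-methyl-3-(triethylsilyloxy)butanoate | CC(C)=CC[C@@H](OC(=O)CC(C)(C)O[Si](CC)(CC)CC)C1=CC(=O)c2c(O)ccc(O)c2C1=O
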